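(Its constants were chosen freely; the rest is arithmetic.)

Count X rather than Z.X: each Z.X takes one X and the scheme has no step that consumes Z.X, so the X made is a ceiling on the product.

| flask | E | J | L | temperature | time |
|---|---|---|---|---|---|
| teal | 20 mM | 16.0 mM | 10.0 mM | 0 °C | 4.0 d |
| grey | 20 mM | 16.0 mM | 10.0 mM | 50 °C | 4.0 d |
| green | 20 mM | 16.0 mM | 10.0 mM | 25 °C | 4.0 d |
| ochre | 20 mM | 16.0 mM | 10.0 mM | −25 °C | 4.0 d |

    Z + X → Z.X (k1 = 3.3 × 10⁻⁴ /M/s, Ea1 = 63.0 kJ/mol)
    J → X (k2 = 1.4 × 10⁻⁵ /s, Ea2 = 94.0 kJ/mol)
    J + L → J.L (k3 = 0.024 /M/s, Ea3 = 49.0 kJ/mol)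
    E → Z (k4 = 1.7 × 10⁻⁵ /s, Ea4 = 92.0 kJ/mol)
    Q ⇌ Z.X, rate k5*(cs5 - [Z.X]) while solid is left; crystals form when [Z.X] > cs5 (cs5 = 3.9 mM, k5 = 6.8 × 10⁻⁴ /s)
    (constants at 25 °C)

- the flask that comes out highest in amount of Z.X, in percent of the E charged, or "all alike" when all lie within 1.5 percentage points (teal / grey / green / ochre / all alike)
- Z.X at the end, in percent of the E charged, teal
- Z.X at the end, in percent of the E charged, grey
- Z.X at the end, in percent of the E charged, green
- Z.X at the end, in percent of the E charged, ochre

- what is said of Z.X includes Q
- Q is a solid; its amount is given per volume of the solution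
- constants are those at 25 °C; use the activation energies for any other temperature

J has two exits, to X at a rate proportional to [J] and to J.L at a rate proportional to [J][L]. Divide the two rates, and [J] and time drop out. Call the first constant over the second r, the split concentration, the [L] at which both exits run equally: 0.583 mM at 25 °C. With C the charge of L, D that of J and X here the total of X made so far, the integral and the balance of J give:

X = r ln(C/[L]), so [L] = C exp(−X/r)

X = D − [J] − C + [L], which is at most D − C + [L]

The activation energies differ by 45.0 kJ/mol, which puts r at 2.38 mM in grey, 0.111 mM in teal and 0.0150 mM in ochre. In grey the exit to X alone has k·t = 90.9, so take [J] as nil and pass back and forth, each pass landing on the other side: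

below: 6.00 mM, which is 30.0% of E

above: 6.80 mM, which is 34.0%

below: 6.57 mM, which is 32.9%

above: 6.63 mM, which is 33.1%

X must still meet Z. Over the second half of the time in grey, [Z] is at least the charge of E less the ceiling on X, so X decays pseudo-first-order with an exponent of at least 5.45. That leaves at most 0.430% of it uncoupled, and the floor for Z.X in grey is 6.54 mM, or 32.7%. The ceiling in green is 6.00 mM, or 30.0%, and teal and ochre read the same. Commit to grey as highest.

The forecast names grey, with 33.1% in grey, 22.4% in green, 0.07% in teal and <0.001% in ochre, on the ground that “Nothing consumes Z.X, so the solubility and crystal step do not affect the total.” Its grey figure stands inside the bracket.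

The simulation gives grey highest: 33.1% in grey, 22.3% in green, 0.0675% in teal, 0% in ochre.

The ratio of capture to loss of J is [L]/r. In ochre it is 660 at the start and 130 at 4.00 d, while grey ends at 0.260.

Now take ochre charged with 4.0 mM of L. With L at 12.2% of its charge, r ln(C/[L]) gives X = 0.0316 mM. That flask holds X at 0.0316 mM and Z.X at 0% after 4.00 d.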